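The numbers in the tables were computed with made-up constants.

**The charges.** Subtract the stray impurity from the enzyme before reading any curve.

| setting | oak | maple | autumn | midnight |
|---|---|---|---|---|
| starting material | 20 mM | 20 mM | 20 mM | 20 mM |
| protic impurity | 2 mM | 2 mM | 2.00 mM | 2.00 mM |
| enzyme | 0.0037 mol% | 0.0062 mol% | 0.0032 mol% | 0.0048 mol% |
| stray impurity | 0.065 µM | 0.065 µM | 0.065 µM | 0.065 µM |
| remark | run made earlier | run made earlier |  |  |
| time |  |  | 2.0 h | 2.0 h |

| run | time / min | product / % | starting material / % |
|---|---|---|---|
| oak | 8.00 | 34 | 55 |
| oak | 15.0 | 45 | 43 |
| oak | 25.0 | 55 | 35 |
| oak | 30.0 | 61 | 30 |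
| oak | 40.0 | 65 | 21 |
| oak | 50.0 | 69 | 20 |
| oak | 60.0 | 73 | 15 |
| maple | 3.00 | 33 | 63 |
| maple | 10.0 | 49 | 43 |
| maple | 15.0 | 59 | 34 |
| maple | 25.0 | 67 | 26 |
| maple | 40.0 | 74 | 12 |
| maple | 50.0 | 81 | 7 |
| maple | 60.0 | 83 | 6 |

(readings scatter by 1.5 percentage points)

1. which of these there is most of at the end, counted by the starting material in it, autumn (starting material / product)
2. which of these there is most of at the end, counted by the starting material in it, midnight (starting material / product)
3. how much there is at the end of the one of these that leads, in percent of the starting material charged: autumn
4. how much there is at the end of the one of these that leads, in percent of the starting material charged: midnight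

- steps thought possible: starting material + enzyme -> product + enzyme; starting material + protic impurity -> quenched substrate; enzyme + stray impurity -> spent catalyst

**Working enzyme.** I took the poisoning as over at once and reckoned with what it leaves free. Oak's enzyme charge of 0.740 µM was more than its 0.065 µM of stray impurity, so the stray impurity was the limiting reagent of that step. That left 0.675 µM working in oak and 1.18 µM in maple. For flasks with these starting material and protic impurity charges, I assumed that pace follows working enzyme. Autumn's maple-equivalent time was 58.7 min: the flask's time multiplied by its working enzyme and divided by maple's.

**Two ways.** Working enzyme reckoned maple faster than oak by a factor of 1.75. The readings gave 1.67, since oak stood at 35% starting material after 25.0 min and maple at 34% after 15.0 min. I trusted the scaling, but the bare loadings also give 1.68, so these readings did not show the subtraction itself. The ceiling also came two ways: 90.0% from the protic impurity charge, and 89.0% as maple's last sum.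

**My reckoning.** Autumn's 58.7 min was a little shorter than maple's last reading at 60.0 min, so I expected about 83% product. Midnight's 91.4 min lay beyond maple's table, so I placed midnight's product between 83% and the ceiling of 90.0%.

**The forecast.** It named product for autumn at 83% and product for midnight at 87%, holding that “Decay is not first order”. Its autumn figure equals mine, and its midnight figure lies inside my bracket.

**The flasks.** Autumn gave 81.5% product and 8.52% starting material; midnight gave 86.4% and 3.56%.

    starting material + enzyme → product + enzyme, rate k1*[starting material]*[enzyme]/(1 + ([starting material]/Km1) + ([product]/Kp1)) (42.7 mM, 0.121 mM, k = 52500 M⁻¹ s⁻¹)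
    starting material + protic impurity → quenched substrate (k = 0.277 M⁻¹ s⁻¹)
    enzyme + stray impurity → spent catalyst (k = 59800 M⁻¹ s⁻¹)

**What ran.** By 1.00 h, autumn held 0% of its stray impurity charge and 0.0508% of its protic impurity charge, with quenched substrate at 9.99% and product at 70.0% of the starting material charged. Through the second hour enzyme stood at 89.8% of its charge, as the subtraction gives (89.8%), while product rose to 81.5%. Autumn's product, at 58.7 min of maple-equivalent time, lay 1.5 percentage points below maple's last reading, against a scatter of 1.5 points. The crowding by starting material made no difference to autumn's product.

**Next flask.** A neighbour of autumn, charged with 0.0013 mol% enzyme, had a maple-equivalent time of 19.9 min, midway between maple's readings at 15.0 min and 25.0 min, whose mean is 63.0% product. The neighbour gave 62.4% product, with 75.0% of its enzyme working.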